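**Retrosynthetic overview**

1. Rings: A = methoxy-bearing ring, B = para-linked ring, C = phenol ring, D = meta-linked ring without further substituents. All four benzene rings are bought; the only ring made is the 19-membered macrocycle.
2. Last disconnection is the O-benzyl ether on ring C. Before it, the macrocycle is opened at the bond between the ring B carbon para to the diaryl ether oxygen and the neighbouring CH2 of the B–C ethano bridge.
3. Enabling feature: both of these carbons are donor positions. The ring B carbon is para to its ether oxygen, and the CH2 is the terminal carbon of a vinyl group standing para to the ring C oxygen. Ring B is therefore carried with Br on that carbon (polarity reversed), and hydroboration of the ring C styrene puts boron exactly on that CH2; a one-pot hydroboration/B-alkyl Suzuki coupling closes the ring at the final oxidation level.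
4. The seco bromo-styrene comes from two diaryl ether styrenes by a first hydroboration/B-alkyl Suzuki coupling (C–I before C–Br), which makes the A–CH2CH2–D bridge.
5. Each diaryl ether styrene is made by Chan–Lam O-arylation of a hydroxybenzaldehyde followed by Wittig methylenation.

Key step: step 6

Remark: the target has no stereocentre and the 19-membered ring is taken as conformationally mobile, so no stereocontrol is needed.

**Route**

Step 1
Reactants: 1 isovanillin (3-hydroxy-4-methoxybenzaldehyde); 2 4-bromophenylboronic acid
Product: 3 3-(4-bromophenoxy)-4-methoxybenzaldehyde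
Conditions: Cu(OAc)2 (20 mol%), pyridine, 4 Å MS, CH2Cl2, O2 (1 atm), rt
Reagents that add atoms: none
Why: Chan–Lam–Evans O-arylation, in which the aryl group passes from boron to divalent copper and C–O reductive elimination from the copper phenoxide gives the diaryl ether at room temperature, leaving the aldehyde and the C–Br bond untouched.

Step 2
Reactants: 3 3-(4-bromophenoxy)-4-methoxybenzaldehyde
Product: 4 2-(4-bromophenoxy)-1-methoxy-4-vinylbenzene
Conditions: Ph3PCH3Br, KOtBu, THF, 0 °C to rt
Reagents that add atoms: methyltriphenylphosphonium bromide, C[P+](c1ccccc1)(c1ccccc1)c1ccccc1.[Br-], acting as its ylide methylenetriphenylphosphorane, C=P(c1ccccc1)(c1ccccc1)c1ccccc1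
Why: Wittig methylenation of an aromatic aldehyde with the non-stabilized ylide is reliable and does not touch the aryl bromide or the diaryl ether.

Step 3
Reactants: 5 4-(benzyloxy)-3-hydroxybenzaldehyde; 6 3-iodophenylboronic acid
Product: 7 4-(benzyloxy)-3-(3-iodophenoxy)benzaldehyde
Conditions: Cu(OAc)2 (20 mol%), pyridine, 4 Å MS, CH2Cl2, O2 (1 atm), rt
Reagents that add atoms: none
Why: Chan–Lam–Evans O-arylation as in step 1; at room temperature the copper catalyst should not engage the C–I bond, and the benzyl ether and aldehyde are inert.

Step 4
Reactants: 7 4-(benzyloxy)-3-(3-iodophenoxy)benzaldehyde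
Product: 8 1-(benzyloxy)-2-(3-iodophenoxy)-4-vinylbenzene
Conditions: Ph3PCH3Br, KOtBu, THF, 0 °C to rt
Reagents that add atoms: methyltriphenylphosphonium bromide, C[P+](c1ccccc1)(c1ccccc1)c1ccccc1.[Br-], acting as its ylide methylenetriphenylphosphorane, C=P(c1ccccc1)(c1ccccc1)c1ccccc1
Why: Wittig methylenation as in step 2; the ylide does not react with the aryl iodide or the benzyl ether.

Step 5
Reactants: 4 2-(4-bromophenoxy)-1-methoxy-4-vinylbenzene; 8 1-(benzyloxy)-2-(3-iodophenoxy)-4-vinylbenzene
Product: 10 1-(benzyloxy)-2-[3-[2-[3-(4-bromophenoxy)-4-methoxyphenyl]ethyl]phenoxy]-4-vinylbenzene (seco bromo-styrene), via alkylborane 9 (not isolated)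
Conditions: 4 (1.15 equiv), 9-BBN (1.1 equiv), THF, 0 °C to rt; then 8 (1.0 equiv), PdCl2(dppf) (5 mol%), AsPh3, aq. Cs2CO3, DMF, rt
Reagents that add atoms: none
Why: B-alkyl Suzuki–Miyaura coupling, in which 9-BBN hydroborates styrene 4 at the terminal carbon and, at room temperature, zerovalent palladium inserts into the C–I bond of 8 far faster than into the C–Br bond on ring B, so only the A–CH2CH2–D bridge should form; the vinyl group of 8 survives because 4 is in excess over 9-BBN and no boron hydride is left.

Step 6
Reactants: 10 seco bromo-styrene
Product: 12 O-benzyl macrocycle (benzyl ether of the target), via alkylborane 11 (not isolated)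
Conditions: 9-BBN (2 equiv), THF, rt; then syringe-pump addition over 12 h into PdCl2(dppf) (15 mol%), AsPh3, aq. Cs2CO3, THF/DMF, 60 °C, final concentration about 2 mM
Reagents that add atoms: none
Why: 9-BBN adds anti-Markovnikov across the vinyl group on ring C, so boron sits on the terminal carbon; after base is added, the hydroxyborate hands this primary alkyl group to the arylpalladium bromide formed by oxidative addition of zerovalent palladium into the C–Br bond of ring B, and reductive elimination joins the CH2 to the ring B carbon para to the ether oxygen. The closest known reaction type is the B-alkyl Suzuki–Miyaura macrocyclization used for cyclophanes and macrolides. The 19-membered ring closes by reductive elimination from a 20-membered aryl(alkyl)palladium ring, with both newly bonded atoms inside the ring, under slow addition at high dilution. No stereocentre is formed. The step needs regioselective hydroboration, secured by the bulk of 9-BBN and the terminal alkene, and ring closure in preference to oligomerization, favoured by dilution, by the single C–Br and single C–B site in 11, and by the two meta-linked diaryl ethers and flexible ethano bridge that let the chain ends meet without strain. The dppf ligand should keep β-hydride elimination of the alkylpalladium slower than reductive elimination.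

Step 7
Reactants: 12 O-benzyl macrocycle
Product: 13 target CNP0132125.0
Conditions: H2 (1 atm), 10% Pd/C, EtOAc/EtOH, rt
Reagents that add atoms: none
Why: Hydrogenolysis of the benzyl aryl ether over palladium on carbon should free the ring C phenol, while the diaryl ethers, the methyl ether and the ethano bridges are inert.

**Compound list**

1 | isovanillin (3-hydroxy-4-methoxybenzaldehyde) | COc1ccc(C=O)cc1O | starting material
2 | 4-bromophenylboronic acid | OB(O)c1ccc(Br)cc1 | starting material
3 | 3-(4-bromophenoxy)-4-methoxybenzaldehyde | COc1ccc(C=O)cc1Oc1ccc(Br)cc1 | intermediate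
4 | 2-(4-bromophenoxy)-1-methoxy-4-vinylbenzene | COc1ccc(C=C)cc1Oc1ccc(Br)cc1 | intermediate
5 | 4-(benzyloxy)-3-hydroxybenzaldehyde | O=Cc1ccc(OCc2ccccc2)c(O)c1 | starting material
6 | 3-iodophenylboronic acid | OB(O)c1cccc(I)c1 | starting material
7 | 4-(benzyloxy)-3-(3-iodophenoxy)benzaldehyde | O=Cc1ccc(OCc2ccccc2)c(Oc2cccc(I)c2)c1 | intermediate
8 | 1-(benzyloxy)-2-(3-iodophenoxy)-4-vinylbenzene | C=Cc1ccc(OCc2ccccc2)c(Oc2cccc(I)c2)c1 | intermediate
9 | 9-[2-[3-(4-bromophenoxy)-4-methoxyphenyl]ethyl]-9-borabicyclo[3.3.1]nonane | COc1ccc(CCB2C3CCCC2CCC3)cc1Oc1ccc(Br)cc1 | intermediate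
10 | 1-(benzyloxy)-2-[3-[2-[3-(4-bromophenoxy)-4-methoxyphenyl]ethyl]phenoxy]-4-vinylbenzene (seco bromo-styrene) | COc1ccc(CCc2cccc(Oc3cc(C=C)ccc3OCc3ccccc3)c2)cc1Oc1ccc(Br)cc1 | intermediate
11 | 9-[2-[4-(benzyloxy)-3-[3-[2-[3-(4-bromophenoxy)-4-methoxyphenyl]ethyl]phenoxy]phenyl]ethyl]-9-borabicyclo[3.3.1]nonane | COc1ccc(CCc2cccc(Oc3cc(CCB4C5CCCC4CCC5)ccc3OCc3ccccc3)c2)cc1Oc1ccc(Br)cc1 | intermediate
12 | O-benzyl macrocycle (benzyl ether of the target on the ring C oxygen) | COc1ccc2cc1Oc1ccc(cc1)CCc1ccc(OCc3ccccc3)c(c1)Oc1cccc(c1)CC2 | intermediate
13 | target CNP0132125.0 (macrocyclic bis(bibenzyl) with OMe on ring A and free OH on ring C) | COc1ccc2cc1Oc1ccc(cc1)CCc1ccc(O)c(c1)Oc1cccc(c1)CC2 | target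

**Step count and risks**

Total step count: 7. Longest linear sequence: 5 steps (1 → 3 → 4 → 10 → 12 → 13, or equally 5 → 7 → 8 → 10 → 12 → 13).

Steps most likely to fail:

Step 6. Intermolecular coupling may outpace ring closure and give oligomers, and the alkylborane may be lost by protodeboronation or β-hydride elimination while oxidative addition into the electron-rich C–Br bond is slow. The fallback sets out from 10 and joins the same two carbons at the alkene oxidation level without any organoboron species. An intramolecular Heck reaction (Pd(OAc)2, P(o-tol)3, K2CO3, DMF, 100 °C, 2 mM) should give the macrocyclic (E)-stilbene benzyl ether F1. Hydrogenation (H2, 10% Pd/C, EtOAc/EtOH, rt) should then saturate the alkene and cleave the benzyl ether in the same flask, so the fallback comes back to the route at 13.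

Step 5. Left-over boron hydride may hydroborate the vinyl group of 8, and that vinyl group may also undergo Heck-type arylation, both leading to mixed or oligomeric products. The fallback sets out from 7, with borane 9 made from 4 as before, so that no second alkene is in the flask during the coupling. Coupling of 9 with 7 (PdCl2(dppf), AsPh3, aq. Cs2CO3, DMF/THF, rt) should give 4-(benzyloxy)-3-[3-[2-[3-(4-bromophenoxy)-4-methoxyphenyl]ethyl]phenoxy]benzaldehyde F2. Wittig methylenation (Ph3PCH3Br, KOtBu, THF, 0 °C) then installs the vinyl group, and the fallback comes back at 10.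

Step 3. Conversion may stall because the hindered ortho-alkoxy phenol, deactivated by the aldehyde, binds copper poorly while the boronic acid is used up by protodeboronation and homocoupling. The fallback sets out from 5 and replaces the oxidative boronic acid coupling by an Ullmann-type coupling with an aryl iodide electrophile: 1,3-diiodobenzene (3 equiv, to suppress double arylation), CuI, N,N-dimethylglycine hydrochloride, Cs2CO3, dioxane, 90 °C. It comes back at 7 and makes no new compound (entry F0).

**Further compounds**

F1 | step 6 | macrocyclic (E)-stilbene benzyl ether (12 with an (E)-CH=CH bridge between rings B and C) | COc1ccc2cc1Oc1ccc(cc1)/C=C/c1ccc(OCc3ccccc3)c(c1)Oc1cccc(c1)CC2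
F2 | step 5 | 4-(benzyloxy)-3-[3-[2-[3-(4-bromophenoxy)-4-methoxyphenyl]ethyl]phenoxy]benzaldehyde | COc1ccc(CCc2cccc(Oc3cc(C=O)ccc3OCc3ccccc3)c2)cc1Oc1ccc(Br)cc1
F0 | step 3 | none | none
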